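Is any of these four set-ups worth a run of its own, or will they end within the margin of one another?

the same everywhere: starting material 0.21 M
- birch: reagent 0.90 equiv; second substrate 5 equiv; run made earlier
- maple: reagent 0.90 equiv; second substrate 7 equiv; run made earlier
- alder: reagent 0.90 equiv; second substrate 11 equiv; run made earlier
- dawn: reagent 0.900 equiv; second substrate 5.00 equiv; one stirred flow tank at steady state, fed with the mixture as stated, mean residence time 40 h
- summer: reagent 0.900 equiv; second substrate 5.00 equiv; one stirred flow tank at steady state, fed with the mixture as stated, mean residence time 200 h
- autumn: reagent 0.900 equiv; second substrate 5.00 equiv (fed, over 32.0 h); all but second substrate at the start; second substrate goes in evenly over 32.0 h, the run ends at 40 h; time 40 h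
- spring: reagent 0.900 equiv; second substrate 5.00 equiv; a closed flask charged with all of it at once and left for 40 h; time 40 h

| birch: time / h | birch: target / % | maple: time / h | maple: target / % | alder: time / h | alder: target / % |
|---|---|---|---|---|---|
| 2.00 | 1.7 | 3.00 | 2.1 | 2.50 | 2.5 |
| 3.00 | 1.6 | 5.00 | 3.6 | 8.00 | 3.1 |
| 5.00 | 2.2 | 8.00 | 3.7 | 15.0 | 4.0 |
| 8.00 | 3.4 | 15.0 | 3.8 | 20.0 | 4.0 |
| 15.0 | 4.4 | 25.0 | 4.5 | 30.0 | 4.5 |
| 25.0 | 4.0 | 40.0 | 5.1 | 40.0 | 5.0 |

(scatter of a reading: 0.3 percentage points)

- the stated concentrations are those of everything mixed, before any reaction; amounts are the same in each set-up
- the numbers in the tables scatter by 0.3 percentage points (one standard deviation)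
- steps under discussion: starting material + reagent -> target; target <-> isomer of the product; second substrate + reagent -> second product; starting material + second substrate -> cross product; 2 reagent -> homo dimer
- the feed brings no volume worth counting
- the earlier runs were made in a closed, stirred flask

- the set-up with the highest amount of target at the outlet or at the end, in percent of the starting material put in ("none" if the first two lie within 2 percentage points) (dawn / summer / autumn / spring / none)
- amount of target at the outlet or at the end, in percent of the starting material put in, dawn
- amount of target at the outlet or at the end, in percent of the starting material put in, summer
- amount of target at the outlet or at the end, in percent of the starting material put in, autumn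
- amount of target at the outlet or at the end, in percent of the starting material put in, spring

1. The reagent, at 0.900 equiv, is the limiting reagent. In the closed runs target climbs quickly, then creeps: at 40 h, maple reads 5.1% and alder 5.0%.

2. Those readings differ by 0.1 percentage points, less than the scatter of 0.3 points, although alder holds more second substrate. So I take their mean, 5.05%, as my reckoning for spring, and for autumn, which receives the same second substrate later.

3. I set 7.05% as the bar, the closed-flask mean plus the margin. A set-up that ends above it clears my reckoning for spring and autumn by the margin.

4. A steady tank fed without target holds at its outlet the net rate of gain of target times its mean residence time. Summer, at 200 h, therefore needs a net gain of 0.88 points per 25.0 h. Maple's readings rose by 1.3 points between 15.0 h and 40.0 h, more than that, though this difference of two readings carries the scatter of both.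

5. But summer's tank is not maple's flask, so I expect summer near the bar, not far above it. I charge summer next and leave autumn and spring uncharged.

6. The forecast gives 8.3% for dawn, 16% for summer, 5.1% for autumn, 4.9% for spring and summer as best, holding that “A stirred tank holds the reagent dilute, which suppresses dimerisation.”

The flasks give 5.23% for dawn, 6.04% for summer, 5.68% for autumn and 5.33% for spring, so the answer to best is none.

    starting material + reagent → target (k = 0.0830 /M/h)
    target ⇌ isomer of the product (K = 0.900, k = 0.270 /h)
    second substrate + reagent → second product (k = 0.00170 /M/h)
    starting material + second substrate → cross product (k = 0.00890 /M/h)
    2 reagent → homo dimer (k = 0.820 /M/h)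

In spring, target turned towards isomer of the product with a forward half-life of 2.6 h, short against 40 h, and the end held 4.71% of isomer of the product beside 62.0% of starting material. Summer's tank held [starting material] at 0.0702 M and [reagent] at 0.0205 M, and its outlet stayed under the bar of 7.05%. Dawn's tank held [starting material] at 0.140 M, and its outlet, at 5.23%, also stayed under the bar.

All runs come from a simulation with constants of no real substance, and the scatter is random.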